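The flavanone half is cut at O1–C8a and C4–C4a. Ring A of the flavanone is unmasked as an aryne (C4a≡C8a) that already carries the apigenin unit at C8, and the O1–C2–C3–C4 chain arrives as an enantiopure (S)-β-silyloxy ester. The key step exploits the ortho relationship of O1 and the C4 carbonyl on ring A and the C5 oxygen next to C4a, which polarises the aryne: the alkoxide adds at C8a and the C4a carbanion closes onto the ester, forming both bonds and the pyranone ring at once without touching C2. The precursor is a tribenzylapigenin bearing at C8 an ortho-silylaryl triflate.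

Key step: step 9

Remark 1: the tetra-ortho-substituted 8,8''-biaryl axis may be configurationally stable; the target structure defines only C2, so the axis is left uncontrolled and its two orientations are treated as one compound.
Remark 2: keto ester 11 is taken as a catalogue compound.

Step 1
Reactants: 1 apigenin
Product: 2 5,7-bis(benzyloxy)-2-[4-(benzyloxy)phenyl]-4H-chromen-4-one
Conditions: BnBr (4 equiv), K2CO3, DMF, 80 °C
Reagents that add atoms: benzyl bromide, BrCc1ccccc1
Why: Williamson etherification of all three phenols; the hydrogen-bonded 5-OH is slowest and needs excess reagent and heat, and carbonate in DMF favours O- over C-alkylation.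

Step 2
Reactants: 2 5,7-bis(benzyloxy)-2-[4-(benzyloxy)phenyl]-4H-chromen-4-one
Product: 3 5,7-bis(benzyloxy)-2-[4-(benzyloxy)phenyl]-8-iodo-4H-chromen-4-one
Conditions: NIS (1.1 equiv), TFA (cat.), CH2Cl2/MeCN, 0 °C → rt, dark
Reagents that add atoms: N-iodosuccinimide, O=C1CCC(=O)N1I
Why: Electrophilic aromatic iodination; in 5-O-alkylated 5,7-dioxygenated flavones ring A is the most electron-rich ring and substitution is known to go to C8 (a free 5-OH would direct to C6).

Step 3
Reactants: 3 5,7-bis(benzyloxy)-2-[4-(benzyloxy)phenyl]-8-iodo-4H-chromen-4-one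
Product: 4 5,7-bis(benzyloxy)-2-[4-(benzyloxy)phenyl]-8-(4,4,5,5-tetramethyl-1,3,2-dioxaborolan-2-yl)-4H-chromen-4-one
Conditions: B2pin2, Pd(dppf)Cl2 (5 mol%), KOAc, 1,4-dioxane, 90 °C
Reagents that add atoms: bis(pinacolato)diboron, CC1(C)OB(OC1(C)C)B1OC(C)(C)C(C)(C)O1
Why: Miyaura borylation of the aryl iodide by zerovalent palladium formed in situ; acetate is too weak a base to drive onward Suzuki coupling of the product.

Step 4
Reactants: 5 3,5-bis(benzyloxy)phenol
Product: 6 3,5-bis(benzyloxy)-2,6-dibromophenol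
Conditions: NBS (2.05 equiv), i-Pr2NH (0.2 equiv), CH2Cl2, −78 → 0 °C
Reagents that add atoms: N-bromosuccinimide, O=C1CCC(=O)N1Br
Why: Amine-mediated ortho-selective electrophilic bromination of a phenol (the N-bromoamine is delivered through hydrogen bonding to the OH); the two ortho positions are equivalent and the para position is flanked by two benzyloxy groups.

Step 5
Reactants: 6 3,5-bis(benzyloxy)-2,6-dibromophenol
Product: 9 3,5-bis(benzyloxy)-2-bromo-6-(trimethylsilyl)phenyl trifluoromethanesulfonate, via aryl trimethylsilyl ether 7 (not isolated), via lithium silylphenoxide 8 (not isolated)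
Conditions: HMDS, THF, 65 °C, then evaporate; n-BuLi (1.05 equiv), THF, −78 °C; Tf2O, −78 → 0 °C
Reagents that add atoms: hexamethyldisilazane, C[Si](C)(C)N[Si](C)(C)C; trifluoromethanesulfonic anhydride, O=S(=O)(OS(=O)(=O)C(F)(F)F)C(F)(F)F
Why: O-silylation, bromine–lithium exchange of one of two equivalent bromides, 1,3 O→C silyl shift (retro-Brook rearrangement) and O-triflation of the phenoxide is the standard route from ortho-bromophenols to ortho-silylaryl triflates; exchange is far faster than benzylic deprotonation at −78 °C.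

Step 6
Reactants: 4 5,7-bis(benzyloxy)-2-[4-(benzyloxy)phenyl]-8-(4,4,5,5-tetramethyl-1,3,2-dioxaborolan-2-yl)-4H-chromen-4-one; 9 3,5-bis(benzyloxy)-2-bromo-6-(trimethylsilyl)phenyl trifluoromethanesulfonate
Product: 10 2-{5,7-bis(benzyloxy)-2-[4-(benzyloxy)phenyl]-4-oxo-4H-chromen-8-yl}-3,5-bis(benzyloxy)-6-(trimethylsilyl)phenyl trifluoromethanesulfonate
Conditions: Pd(OAc)2 (5 mol%), SPhos (10 mol%), K3PO4, toluene/H2O (10:1), 80 °C
Reagents that add atoms: none
Why: Suzuki–Miyaura coupling with a bulky electron-rich biarylphosphine suited to tetra-ortho-substituted biaryls; oxidative addition should occur at C–Br and not at the C–OTf bond shielded by the silyl group, and without fluoride the silyl triflate should persist.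

Step 7
Reactants: 11 ethyl 3-[4-(benzyloxy)phenyl]-3-oxopropanoate
Product: 12 ethyl (S)-3-[4-(benzyloxy)phenyl]-3-hydroxypropanoate
Conditions: RuCl(p-cymene)[(S,S)-TsDPEN] (1 mol%), HCO2H/Et3N (5:2), EtOAc, 30 °C
Reagents that add atoms: none
Why: Noyori asymmetric transfer hydrogenation; the (S,S)-TsDPEN complex of divalent ruthenium delivers hydride to the Re face of aryl ketones, which sets the (S) carbinol centre that becomes C2.

Step 8
Reactants: 12 ethyl (S)-3-[4-(benzyloxy)phenyl]-3-hydroxypropanoate
Product: 13 ethyl (S)-3-[4-(benzyloxy)phenyl]-3-[(trimethylsilyl)oxy]propanoate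
Conditions: TMSCl, imidazole, CH2Cl2, 0 °C; filtration through Et3N-washed silica
Reagents that add atoms: chlorotrimethylsilane, C[Si](C)(C)Cl
Why: Standard silylation of a secondary alcohol; the trimethylsilyl ether serves as a proton-free latent alkoxide for the next step.

Step 9
Reactants: 10 2-{5,7-bis(benzyloxy)-2-[4-(benzyloxy)phenyl]-4-oxo-4H-chromen-8-yl}-3,5-bis(benzyloxy)-6-(trimethylsilyl)phenyl trifluoromethanesulfonate; 13 ethyl (S)-3-[4-(benzyloxy)phenyl]-3-[(trimethylsilyl)oxy]propanoate
Product: 16 (2S)-5,7-bis(benzyloxy)-2-[4-(benzyloxy)phenyl]-8-{5,7-bis(benzyloxy)-2-[4-(benzyloxy)phenyl]-4-oxo-4H-chromen-8-yl}chroman-4-one, via caesium alkoxide 14 (not isolated), via aryne 15 (not isolated)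
Conditions: 13 (2.5 equiv), anhydrous CsF, 18-crown-6, toluene, 0 → 23 °C; pH 7 buffer quench
Reagents that add atoms: none
Why: Proposed new method: fluoride unmasks the caesium alkoxide 14 from 13 and triggers 1,2-elimination of 10 to the aryne 15 (C4a≡C8a); the alkoxide oxygen adds to C8a, and the C4a aryl anion so formed, having no proton to pick up, attacks the pendant ethyl ester and expels ethoxide, which is silylated and carries the chain. The closest known reaction types are the aryne annulation of salicylate esters to xanthones (phenoxide addition, then intramolecular acyl trapping) and the fluoride-mediated O-arylation of aliphatic alcohols by arynes; the use of an aliphatic β-oxido ester to give a chroman-4-one is the untested extension. Ring C closes by a 6-exo-trig acyl substitution of the aryl anion at the ester carbonyl. No stereocentre is formed: C2 comes from 12 with its (S) configuration and no bond to it is broken, so the reaction need only be kept cold and short enough that retro-aldol of 14 and base-induced ring opening of 16 do not erode it. The regioselectivity needed (oxygen at C8a, acyl at C4a) should be secured by the C5 benzyloxy group, whose inductive effect distorts the aryne so that nucleophiles add at the distal carbon C8a and charge develops at C4a next to oxygen; the orthogonal tetra-ortho-substituted biaryl should keep the flavone oxygens away from the in-plane aryne orbital.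

Step 10
Reactants: 16 (2S)-5,7-bis(benzyloxy)-2-[4-(benzyloxy)phenyl]-8-{5,7-bis(benzyloxy)-2-[4-(benzyloxy)phenyl]-4-oxo-4H-chromen-8-yl}chroman-4-one
Product: 17 (2S)-5,7-dihydroxy-2-(4-hydroxyphenyl)-8-[5,7-dihydroxy-2-(4-hydroxyphenyl)-4-oxo-4H-chromen-8-yl]chroman-4-one
Conditions: H2 (1 atm), 10% Pd/C, THF/MeOH (1:1), rt
Reagents that add atoms: none
Why: Hydrogenolysis of the six benzyl ethers under neutral conditions should leave the flavone C2=C3 bond and both aryl ketones intact at ambient pressure and cannot epimerise C2, since neither base nor acid is present.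

Compound list
1 | apigenin, 5,7-dihydroxy-2-(4-hydroxyphenyl)-4H-chromen-4-one | O=c1cc(-c2ccc(O)cc2)oc2cc(O)cc(O)c12 | starting material
2 | 5,7-bis(benzyloxy)-2-[4-(benzyloxy)phenyl]-4H-chromen-4-one (tri-O-benzylapigenin) | O=c1cc(-c2ccc(OCc3ccccc3)cc2)oc2cc(OCc3ccccc3)cc(OCc3ccccc3)c12 | intermediate
3 | 5,7-bis(benzyloxy)-2-[4-(benzyloxy)phenyl]-8-iodo-4H-chromen-4-one | O=c1cc(-c2ccc(OCc3ccccc3)cc2)oc2c(I)c(OCc3ccccc3)cc(OCc3ccccc3)c12 | intermediate
4 | 5,7-bis(benzyloxy)-2-[4-(benzyloxy)phenyl]-8-(4,4,5,5-tetramethyl-1,3,2-dioxaborolan-2-yl)-4H-chromen-4-one | O=c1cc(-c2ccc(OCc3ccccc3)cc2)oc2c(B3OC(C)(C)C(C)(C)O3)c(OCc3ccccc3)cc(OCc3ccccc3)c12 | intermediate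
5 | 3,5-bis(benzyloxy)phenol | Oc1cc(OCc2ccccc2)cc(OCc2ccccc2)c1 | starting material
6 | 3,5-bis(benzyloxy)-2,6-dibromophenol | Oc1c(Br)c(OCc2ccccc2)cc(OCc2ccccc2)c1Br | intermediate
7 | [3,5-bis(benzyloxy)-2,6-dibromophenoxy]trimethylsilane (not isolated) | C[Si](C)(C)Oc1c(Br)c(OCc2ccccc2)cc(OCc2ccccc2)c1Br | intermediate
8 | lithium 3,5-bis(benzyloxy)-2-bromo-6-(trimethylsilyl)phenoxide (not isolated) | [Li+].[O-]c1c(Br)c(OCc2ccccc2)cc(OCc2ccccc2)c1[Si](C)(C)C | intermediate
9 | 3,5-bis(benzyloxy)-2-bromo-6-(trimethylsilyl)phenyl trifluoromethanesulfonate | O=S(=O)(Oc1c(Br)c(OCc2ccccc2)cc(OCc2ccccc2)c1[Si](C)(C)C)C(F)(F)F | intermediate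
10 | 2-{5,7-bis(benzyloxy)-2-[4-(benzyloxy)phenyl]-4-oxo-4H-chromen-8-yl}-3,5-bis(benzyloxy)-6-(trimethylsilyl)phenyl trifluoromethanesulfonate (triflate next to the biaryl bond, silyl group next to a benzyloxy group) | O=c1cc(-c2ccc(OCc3ccccc3)cc2)oc2c(-c3c(OCc4ccccc4)cc(OCc4ccccc4)c([Si](C)(C)C)c3OS(=O)(=O)C(F)(F)F)c(OCc3ccccc3)cc(OCc3ccccc3)c12 | intermediate
11 | ethyl 3-[4-(benzyloxy)phenyl]-3-oxopropanoate | CCOC(=O)CC(=O)c1ccc(OCc2ccccc2)cc1 | starting material
12 | ethyl (S)-3-[4-(benzyloxy)phenyl]-3-hydroxypropanoate | CCOC(=O)C[C@@H](c1ccc(OCc2ccccc2)cc1)O | intermediate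
13 | ethyl (S)-3-[4-(benzyloxy)phenyl]-3-[(trimethylsilyl)oxy]propanoate | CCOC(=O)C[C@@H](c1ccc(OCc2ccccc2)cc1)O[Si](C)(C)C | intermediate
14 | caesium (S)-1-[4-(benzyloxy)phenyl]-3-ethoxy-3-oxopropan-1-olate (not isolated) | [Cs+].CCOC(=O)C[C@@H](c1ccc(OCc2ccccc2)cc1)[O-] | intermediate
15 | aryne: 8-[2,4-bis(benzyloxy)cyclohexa-1,3-dien-5-yn-1-yl]-5,7-bis(benzyloxy)-2-[4-(benzyloxy)phenyl]-4H-chromen-4-one, the 3,5-bis(benzyloxy)benzyne carrying the flavone at C6 (not isolated) | O=c1cc(-c2ccc(OCc3ccccc3)cc2)oc2c(C3=C(OCc4ccccc4)C=C(OCc4ccccc4)C#C3)c(OCc3ccccc3)cc(OCc3ccccc3)c12 | intermediate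
16 | (2S)-5,7-bis(benzyloxy)-2-[4-(benzyloxy)phenyl]-8-{5,7-bis(benzyloxy)-2-[4-(benzyloxy)phenyl]-4-oxo-4H-chromen-8-yl}chroman-4-one (hexabenzyl ether of the target) | O=C1C[C@@H](c2ccc(OCc3ccccc3)cc2)Oc2c1c(OCc1ccccc1)cc(OCc1ccccc1)c2-c1c(OCc2ccccc2)cc(OCc2ccccc2)c2c(=O)cc(-c3ccc(OCc4ccccc4)cc3)oc12 | intermediate
17 | (2S)-5,7-dihydroxy-2-(4-hydroxyphenyl)-8-[5,7-dihydroxy-2-(4-hydroxyphenyl)-4-oxo-4H-chromen-8-yl]chroman-4-one (CNP0339995.1, (2S)-2,3-dihydrocupressuflavone) | O=C1C[C@@H](c2ccc(O)cc2)Oc2c1c(O)cc(O)c2-c1c(O)cc(O)c2c(=O)cc(-c3ccc(O)cc3)oc12 | target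

Total step count: 10. Longest linear sequence: 6 steps (steps 1, 2, 3, 6, 9, 10).

Steps most likely to fail

1. Step 9 (proposed new method). Addition of the secondary alkoxide next to the biaryl axis may be slow. That would let retro-aldol fragmentation or elimination of the alkoxide, proton capture by the aryl anion in place of acyl transfer, or addition in the reverse sense take over. Base-induced ring opening of the product would also erode the configuration at C2. The fallback uses known chemistry and sets out from 10. The aryne is generated with CsF in THF at 125 °C (sealed tube) in the presence of commercial (E)-4-(benzyloxy)cinnamic acid. The established insertion of arynes into the C–O bond of carboxylic acids should give the 2'-hydroxychalcone F1, forming O–C8a and C4–C4a in one operation: the carboxylate adds at C8a, the aryl anion attacks the carboxyl carbon and the four-membered adduct opens. Under the same fluoride conditions F1 should close by oxa-Michael addition to the racemic flavanone F2. Resolution of F2 by preparative HPLC on a chiral stationary phase (amylose tris(3,5-dimethylphenylcarbamate)) returns to the route at 16; the unwanted enantiomer is equilibrated through F1 with catalytic base and recycled.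

2. Step 6. The hot, basic coupling conditions may release the aryne without fluoride or cleave the triflate. Oxidative addition may occur at C–OTf instead of C–Br, and the di-ortho-oxygenated boronate 4 may protodeboronate before the slow tetra-ortho coupling. The fallback forms the biaryl before the triflate exists and sets out from 6. Silylation with HMDS, bromine–lithium exchange with n-BuLi and retro-Brook rearrangement as in step 5, but with an aqueous NH4Cl quench, should give the bromo silyl phenol F3. Suzuki–Miyaura coupling of F3 with 4 (Pd(OAc)2, SPhos, K3PO4) should give the biaryl phenol F4, which is triflated with Tf2O and pyridine in CH2Cl2 at 0 °C. This returns to the route at 10.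

3. Step 4. Bromination may occur at the para position between the two benzyloxy groups, or go on to the tribromide, giving mixtures that are hard to separate. The fallback fixes the substitution pattern by directed ortho-metalation and sets out from 5. Isopropyl isocyanate with catalytic Et3N should give the N-isopropyl carbamate F5. In situ N-silylation (TBSOTf, TMEDA), ortho-lithiation with n-BuLi/TMEDA at −78 °C and a TMSCl quench should give the ortho-silyl carbamate F6. A second directed lithiation at the remaining position between the carbamate and a benzyloxy group, quenched with 1,2-dibromotetrachloroethane, should give the bromo silyl carbamate F7. Cleavage with Et2NH and DBU in MeCN at 40 °C liberates the phenol F3, which is triflated in the same pot with PhNTf2. This returns to the route at 9 and bypasses 6, 7 and 8.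

Further compounds
F1 | step 9 | (E)-1-{4,6-bis(benzyloxy)-3-[5,7-bis(benzyloxy)-2-(4-(benzyloxy)phenyl)-4-oxo-4H-chromen-8-yl]-2-hydroxyphenyl}-3-[4-(benzyloxy)phenyl]prop-2-en-1-one (2'-hydroxychalcone) | O=C(/C=C/c1ccc(OCc2ccccc2)cc1)c1c(O)c(-c2c(OCc3ccccc3)cc(OCc3ccccc3)c3c(=O)cc(-c4ccc(OCc5ccccc5)cc4)oc23)c(OCc2ccccc2)cc1OCc1ccccc1
F2 | step 9 | racemic 5,7-bis(benzyloxy)-2-[4-(benzyloxy)phenyl]-8-{5,7-bis(benzyloxy)-2-[4-(benzyloxy)phenyl]-4-oxo-4H-chromen-8-yl}chroman-4-one | O=C1CC(c2ccc(OCc3ccccc3)cc2)Oc2c1c(OCc1ccccc1)cc(OCc1ccccc1)c2-c1c(OCc2ccccc2)cc(OCc2ccccc2)c2c(=O)cc(-c3ccc(OCc4ccccc4)cc3)oc12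
F3 | step 6 | 3,5-bis(benzyloxy)-2-bromo-6-(trimethylsilyl)phenol | Oc1c(Br)c(OCc2ccccc2)cc(OCc2ccccc2)c1[Si](C)(C)C
F4 | step 6 | 5,7-bis(benzyloxy)-2-[4-(benzyloxy)phenyl]-8-[4,6-bis(benzyloxy)-2-hydroxy-3-(trimethylsilyl)phenyl]-4H-chromen-4-one | O=c1cc(-c2ccc(OCc3ccccc3)cc2)oc2c(-c3c(OCc4ccccc4)cc(OCc4ccccc4)c([Si](C)(C)C)c3O)c(OCc3ccccc3)cc(OCc3ccccc3)c12
F5 | step 4 | 3,5-bis(benzyloxy)phenyl N-isopropylcarbamate | CC(C)NC(=O)Oc1cc(OCc2ccccc2)cc(OCc2ccccc2)c1
F6 | step 4 | 3,5-bis(benzyloxy)-2-(trimethylsilyl)phenyl N-isopropylcarbamate | CC(C)NC(=O)Oc1cc(OCc2ccccc2)cc(OCc2ccccc2)c1[Si](C)(C)C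
F7 | step 4 | 3,5-bis(benzyloxy)-2-bromo-6-(trimethylsilyl)phenyl N-isopropylcarbamate | CC(C)NC(=O)Oc1c(Br)c(OCc2ccccc2)cc(OCc2ccccc2)c1[Si](C)(C)C
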